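**Plan**
- Retrosynthesis: C2–Br is removed first (electrophilic bromination), N1–H is masked as N‑tosyl, and the C3–S bond is traced back to the C3 ketone of an indolin‑3‑one. That ketone is then cut at N1–C7a and C3–C3a in one operation.
- Enabling feature: in the benzene ring, C7a (bearing N1) lies next to C7–H and C3a (bearing C3) lies next to C4–Br. The C3a–C7a bond therefore corresponds to the triple bond of 3,4,5‑tribromobenzyne, polarised by the C4 bromine in the sense required.
- Forward: the benzene ring is bought as 3,4,5‑tribromoaniline and converted into an ortho‑silyl aryl triflate. Glycine supplies N1, C2 and C3, and the five‑membered ring closes in the aryne annulation.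
- The ketone is then aromatised with methanethiol, the tosyl group is removed and C2 is brominated.
- Stereochemistry: the target is achiral and has no stereocentre; the only selectivity to control is the regiochemistry of aryne capture.

Key step: step 7

Assumption: 3,4,5‑tribromoaniline is taken as a catalogue compound, and methanethiol (b.p. about 6 °C) is handled condensed in a pressure tube.

**Route**

Step 1
Reactants: 1 3,4,5‑tribromoaniline
Product: 3 3,4,5‑tribromophenol, via 3,4,5‑tribromobenzenediazonium hydrogensulfate 2 (not isolated)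
Conditions: NaNO2, conc. H2SO4/AcOH, 0–5 °C; then 40% aq. H2SO4, reflux
Reagents that add atoms: water, O (oxygen of the phenol); sodium nitrite, [Na+].[O-]N=O (outer nitrogen of 2 only, lost again as N2)
Why: Diazotisation of the weakly basic aniline with nitrosylsulfuric acid and thermal hydrolysis of the diazonium salt (phenol synthesis by diazonium hydrolysis) should replace NH2 by OH without touching the three C–Br bonds.

Step 2
Reactants: 3 3,4,5‑tribromophenol; 4 N,N‑diethylcarbamoyl chloride
Product: 5 3,4,5‑tribromophenyl N,N‑diethylcarbamate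
Conditions: Et2NCOCl, K2CO3, MeCN, reflux
Reagents that add atoms: N,N‑diethylcarbamoyl chloride 4, CCN(CC)C(=O)Cl
Why: O‑Carbamoylation of the acidic phenol should install the strongest oxygen‑based directing group for ortho‑metalation.

Step 3
Reactants: 5 3,4,5‑tribromophenyl N,N‑diethylcarbamate; 6 chlorotrimethylsilane
Product: 8 3,4,5‑tribromo‑2‑(trimethylsilyl)phenyl N,N‑diethylcarbamate, via 2‑lithio‑3,4,5‑tribromophenyl N,N‑diethylcarbamate 7 (not isolated)
Conditions: TMSCl (3 equiv) premixed with 5; lithium 2,2,6,6‑tetramethylpiperidide (LiTMP, 1.05 equiv, from the amine and n‑BuLi) added dropwise, THF, −78 °C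
Reagents that add atoms: chlorotrimethylsilane 6, C[Si](C)(C)Cl; LiTMP, [Li+].CC1(C)CCCC(C)(C)[N-]1 (lithium of 7 only)
Why: Directed ortho‑metalation under in‑situ‑quench conditions should work because the C2–H between the carbamate and bromine is the most acidic proton, the two such sites are equivalent by symmetry, and the silyl chloride present from the start should trap 7 before it can lose LiBr, undergo halogen dance or suffer anionic ortho‑Fries rearrangement.

Step 4
Reactants: 8 3,4,5‑tribromo‑2‑(trimethylsilyl)phenyl N,N‑diethylcarbamate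
Product: 9 3,4,5‑tribromo‑2‑(trimethylsilyl)phenol
Conditions: Cp2Zr(H)Cl (2 equiv), THF, rt; aq. NH4Cl
Reagents that add atoms: none
Why: Reductive cleavage of the aryl O‑carbamate with Cp2Zr(H)Cl (hydrozirconation of the C=O, then collapse to phenoxide and formamide) is neutral and should spare the C–Si and C–Br bonds that basic or acidic hydrolysis would endanger.

Step 5
Reactants: 9 3,4,5‑tribromo‑2‑(trimethylsilyl)phenol; 10 trifluoromethanesulfonic anhydride
Product: 11 3,4,5‑tribromo‑2‑(trimethylsilyl)phenyl trifluoromethanesulfonate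
Conditions: Tf2O, pyridine, CH2Cl2, 0 °C
Reagents that add atoms: trifluoromethanesulfonic anhydride 10, FC(F)(F)S(=O)(=O)OS(=O)(=O)C(F)(F)F
Why: Standard O‑triflation of a phenol should give the ortho‑silyl aryl triflate needed for fluoride‑induced aryne release.

Step 6
Reactants: 12 glycine methyl ester hydrochloride; 13 4‑toluenesulfonyl chloride
Product: 14 methyl N‑tosylglycinate
Conditions: TsCl, Et3N (2.2 equiv), CH2Cl2, 0 °C to rt
Reagents that add atoms: 4‑toluenesulfonyl chloride 13, Cc1ccc(cc1)S(=O)(=O)Cl
Why: N‑Sulfonylation of the primary amine should give the NH‑acidic sulfonamide that serves as the nitrogen nucleophile and carries the ester as internal acylating agent.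

Step 7
Reactants: 11 3,4,5‑tribromo‑2‑(trimethylsilyl)phenyl trifluoromethanesulfonate; 14 methyl N‑tosylglycinate
Product: 17 4,5,6‑tribromo‑1‑tosylindolin‑3‑one, via 3,4,5‑tribromobenzyne 15 (not isolated), via caesium aryl anion 16 (not isolated)
Conditions: CsF (3 equiv), MeCN, rt; 11 added slowly to 14 (1.5 equiv)
Reagents that add atoms: caesium fluoride, [Cs+].[F-] (counter‑ion of 16 only; no atom of it reaches 17)
Why: Fluoride attacks silicon in 11 and triflate, a far better leaving group than the bromide on the other flank, departs to give aryne 15, in which the bromine at C3 bends the triple bond so that C1, the terminus away from bromine and next to C–H, is the more linear and more electrophilic carbon. The sulfonamide anion of 14 should therefore add at C1 (N1–C7a), placing the charge at C2 beside the inductively stabilising C–Br as aryl anion 16. Anion 16 attacks the ester carbonyl in a 5‑exo‑trig closure and the tetrahedral adduct expels methoxide, which forms C3–C3a and the five‑membered ring of 17. The closest known reaction type is the aryne annulation of N‑sulfonyl α‑amino esters to indolin‑3‑ones, a relative of the aryne routes to acridones and xanthones from 2‑aminobenzoates and salicylates. No stereocentre is formed. The step needs regioselective N‑addition, which the C4 bromine (aryne distortion) and the lower hindrance beside C7–H both secure, and it needs acylation to outrun protonation or bromide loss from 16, which the intramolecular five‑membered transition state should provide.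

Step 8
Reactants: 17 4,5,6‑tribromo‑1‑tosylindolin‑3‑one; 18 methanethiol
Product: 19 4,5,6‑tribromo‑3‑(methylsulfanyl)‑1‑tosyl‑1H‑indole
Conditions: MeSH (excess), TsOH·H2O (cat.), 4 Å molecular sieves, toluene, sealed tube, 80 °C
Reagents that add atoms: methanethiol 18, CS
Why: Acid‑catalysed thiol addition to the ketone followed by dehydration gives the vinyl sulfide, which here is the aromatic 3‑sulfenylindole, a condensation known for N‑acyl and N‑sulfonyl indoxyls.

Step 9
Reactants: 19 4,5,6‑tribromo‑3‑(methylsulfanyl)‑1‑tosyl‑1H‑indole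
Product: 20 4,5,6‑tribromo‑3‑(methylsulfanyl)‑1H‑indole
Conditions: Cs2CO3 (3 equiv), THF/MeOH 2:1, rt
Reagents that add atoms: none
Why: Base‑mediated methanolysis of the N–sulfonyl bond (Cs2CO3/MeOH detosylation) is fast for indoles whose anion is stabilised by electron‑withdrawing groups, as by the three bromines here, and should leave C–Br and C–S untouched.

Step 10
Reactants: 20 4,5,6‑tribromo‑3‑(methylsulfanyl)‑1H‑indole; 21 N‑bromosuccinimide
Product: 22 2,4,5,6‑tetrabromo‑3‑(methylsulfanyl)‑1H‑indole
Conditions: NBS (1.0 equiv), CH2Cl2, −20 to 0 °C, dark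
Reagents that add atoms: N‑bromosuccinimide 21, O=C1CCC(=O)N1Br
Why: Electrophilic aromatic bromination should occur at C2 because C3 is blocked by sulfur and C2 is the only free pyrrole carbon, far more reactive than the deactivated C7.

**Compound list**
1 | 3,4,5‑tribromoaniline | Nc1cc(Br)c(Br)c(Br)c1 | starting material
2 | 3,4,5‑tribromobenzenediazonium hydrogensulfate | N#[N+]c1cc(Br)c(Br)c(Br)c1.OS(=O)(=O)[O-] | intermediate
3 | 3,4,5‑tribromophenol | Oc1cc(Br)c(Br)c(Br)c1 | intermediate
4 | N,N‑diethylcarbamoyl chloride | CCN(CC)C(=O)Cl | starting material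
5 | 3,4,5‑tribromophenyl N,N‑diethylcarbamate | CCN(CC)C(=O)Oc1cc(Br)c(Br)c(Br)c1 | intermediate
6 | chlorotrimethylsilane | C[Si](C)(C)Cl | starting material
7 | 2‑lithio‑3,4,5‑tribromophenyl N,N‑diethylcarbamate | [Li]c1c(OC(=O)N(CC)CC)cc(Br)c(Br)c1Br | intermediate
8 | 3,4,5‑tribromo‑2‑(trimethylsilyl)phenyl N,N‑diethylcarbamate | CCN(CC)C(=O)Oc1cc(Br)c(Br)c(Br)c1[Si](C)(C)C | intermediate
9 | 3,4,5‑tribromo‑2‑(trimethylsilyl)phenol | C[Si](C)(C)c1c(O)cc(Br)c(Br)c1Br | intermediate
10 | trifluoromethanesulfonic anhydride | FC(F)(F)S(=O)(=O)OS(=O)(=O)C(F)(F)F | starting material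
11 | 3,4,5‑tribromo‑2‑(trimethylsilyl)phenyl trifluoromethanesulfonate | C[Si](C)(C)c1c(Br)c(Br)c(Br)cc1OS(=O)(=O)C(F)(F)F | intermediate
12 | glycine methyl ester hydrochloride | COC(=O)CN.Cl | starting material
13 | 4‑toluenesulfonyl chloride | Cc1ccc(cc1)S(=O)(=O)Cl | starting material
14 | methyl N‑tosylglycinate | COC(=O)CNS(=O)(=O)c1ccc(C)cc1 | intermediate
15 | 3,4,5‑tribromobenzyne (aryne carbons C1 and C2, bromines on C3, C4 and C5) | BrC1=C(Br)C(Br)=CC#C1 | intermediate
16 | caesium salt of the aryl anion of methyl N‑(3,4,5‑tribromophenyl)‑N‑tosylglycinate (carbanion on the ring carbon between C–N and C–Br) | COC(=O)CN(C1=[C-]C(Br)=C(Br)C(Br)=C1)S(=O)(=O)c1ccc(C)cc1.[Cs+] | intermediate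
17 | 4,5,6‑tribromo‑1‑tosylindolin‑3‑one | Cc1ccc(cc1)S(=O)(=O)N1CC(=O)c2c(Br)c(Br)c(Br)cc21 | intermediate
18 | methanethiol | CS | starting material
19 | 4,5,6‑tribromo‑3‑(methylsulfanyl)‑1‑tosyl‑1H‑indole | CSc1cn(S(=O)(=O)c2ccc(C)cc2)c2cc(Br)c(Br)c(Br)c12 | intermediate
20 | 4,5,6‑tribromo‑3‑(methylsulfanyl)‑1H‑indole | CSc1c[nH]c2cc(Br)c(Br)c(Br)c12 | intermediate
21 | N‑bromosuccinimide | O=C1CCC(=O)N1Br | starting material
22 | 2,4,5,6‑tetrabromo‑3‑(methylsulfanyl)‑1H‑indole | CSc1c(Br)[nH]c2cc(Br)c(Br)c(Br)c12 | target

**Count**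
Total steps: 10. Longest linear sequence: 9 (steps 1–5 and 7–10); step 6 is a one‑step side branch.

**Steps most likely to fail**

Step 7. Aryl anion 16 may be protonated (by the acidic α‑CH2, the N–H or the solvent) or may lose its neighbouring bromide to form a second aryne before it acylates. The acidic C2 methylene of the product may also be arylated by further aryne. Fallback, setting out from 1 and coming back at 20: the aryne is given up and the pyrrole ring is built by a Gassman indole synthesis. Aniline 1 is N‑chlorinated with t‑BuOCl in CH2Cl2 at −78 °C to N‑chloro‑3,4,5‑tribromoaniline F1. Addition of (methylsulfanyl)acetaldehyde dimethyl acetal gives (2,2‑dimethoxyethyl)(methyl)[(3,4,5‑tribromophenyl)amino]sulfonium chloride F2. Et3N forms the ylide, whose Sommelet–Hauser [2,3]‑shift onto either of the two equivalent ortho carbons, followed by rearomatisation, delivers 3,4,5‑tribromo‑2‑[2,2‑dimethoxy‑1‑(methylsulfanyl)ethyl]aniline F3. Dilute HCl in Et2O then closes the ring with loss of methanol to 20, which already carries the C3 sulfide, and step 10 follows.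

Step 3. The lithiated polybromoarene may eliminate LiBr, scramble its halogens (halogen dance) or transfer the carbamoyl group to carbon, and the second ortho site may be silylated as well. Fallback, setting out from 3 and coming back at 9, so that steps 2 and 4 are also bypassed: the silicon is delivered intramolecularly from oxygen. Phenol 3 is mono‑iodinated at one of its equivalent ortho positions (NIS 1.0 equiv, cat. TsOH, MeCN) to 3,4,5‑tribromo‑2‑iodophenol F4. Hexamethyldisilazane converts it into trimethyl(3,4,5‑tribromo‑2‑iodophenoxy)silane F5. n‑BuLi (1.0 equiv, THF/Et2O, −100 °C) exchanges the iodine selectively to give [2,3,4‑tribromo‑6‑(trimethylsilyloxy)phenyl]lithium F6. This should undergo the retro‑Brook 1,3‑shift of silicon from oxygen to carbon faster than it loses LiBr, and aqueous NH4Cl then gives 9.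

Step 10. Bromine may be transferred to sulfur (leading to S‑oxidation on work‑up) or the electron‑rich pyrrole ring may be over‑oxidised instead of being cleanly substituted at C2. Fallback, setting out from 19 and coming back at 22: bromine is introduced by deprotonation rather than by electrophilic attack on the free indole. N‑Tosylindole 19 is magnesiated at C2 with (2,2,6,6‑tetramethylpiperidin‑1‑yl)magnesium chloride–lithium chloride, TMPMgCl·LiCl (THF, 0 °C), to chloro[4,5,6‑tribromo‑3‑(methylsulfanyl)‑1‑tosyl‑1H‑indol‑2‑yl]magnesium F7. Quenching with 1,2‑dibromo‑1,1,2,2‑tetrachloroethane gives 2,4,5,6‑tetrabromo‑3‑(methylsulfanyl)‑1‑tosyl‑1H‑indole F8. Cs2CO3 in THF/MeOH at rt then removes the tosyl group to give 22.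

**Further compounds**
F1 | step 7 | N‑chloro‑3,4,5‑tribromoaniline | ClNc1cc(Br)c(Br)c(Br)c1
F2 | step 7 | (2,2‑dimethoxyethyl)(methyl)[(3,4,5‑tribromophenyl)amino]sulfonium chloride | COC(OC)C[S+](C)Nc1cc(Br)c(Br)c(Br)c1.[Cl-]
F3 | step 7 | 3,4,5‑tribromo‑2‑[2,2‑dimethoxy‑1‑(methylsulfanyl)ethyl]aniline | COC(OC)C(SC)c1c(N)cc(Br)c(Br)c1Br
F4 | step 3 | 3,4,5‑tribromo‑2‑iodophenol | Oc1cc(Br)c(Br)c(Br)c1I
F5 | step 3 | trimethyl(3,4,5‑tribromo‑2‑iodophenoxy)silane | C[Si](C)(C)Oc1cc(Br)c(Br)c(Br)c1I
F6 | step 3 | [2,3,4‑tribromo‑6‑(trimethylsilyloxy)phenyl]lithium | C[Si](C)(C)Oc1cc(Br)c(Br)c(Br)c1[Li]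
F7 | step 10 | chloro[4,5,6‑tribromo‑3‑(methylsulfanyl)‑1‑tosyl‑1H‑indol‑2‑yl]magnesium | CSc1c([Mg]Cl)n(S(=O)(=O)c2ccc(C)cc2)c2cc(Br)c(Br)c(Br)c12
F8 | step 10 | 2,4,5,6‑tetrabromo‑3‑(methylsulfanyl)‑1‑tosyl‑1H‑indole | CSc1c(Br)n(S(=O)(=O)c2ccc(C)cc2)c2cc(Br)c(Br)c(Br)c12
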